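## Structural features

The target is a flavonol, a 4H-chromen-4-one. Ring A (C4a, C5, C6, C7, C8, C8a) is fused through C4a–C8a to the 4-pyranone ring C (O1, C2, C3, C4), and ring B, a 3-hydroxy-4,5-dimethoxyphenyl group, is joined to C2 by one C(sp2)–C(sp2) bond. Ring A bears hydroxyls at C5 and C7 and a methoxy group at C8, ring C bears the enolic hydroxyl at C3 next to the C4 carbonyl, and ring B bears one hydroxyl beside two methoxy groups. There is no stereocentre and no stereogenic double bond, so the problem is regiochemistry: four free hydroxyls must be told apart from three methoxy groups. The fragile points are the electron-rich polyphenol, which oxidises in air under base, and the 5-hydroxy-8-methoxy pattern, which hot strong acid can scramble to the 6-methoxy isomer by opening and reclosing ring C (Wessely–Moser rearrangement); the last steps must therefore be neutral. The real difficulty is placing the methoxy group at C8 and not at C6: the usual precursor, a 2,4,6-trioxygenated 3-methoxyphenyl ketone, has two ortho oxygens, and either can become O1. The feature the key step exploits is that O1, C2, C3 with its hydroxyl, C4 with its carbonyl, C4a and C8a, together with C8 and the oxygen on it, are atom for atom the skeleton of kojic acid 4 (ring oxygen, C6, C5–OH, C4=O, C3, C2 and the hydroxymethyl group). What is left of ring A (C5, C6, C7 and the oxygens on C5 and C7) is a three-carbon unit at the malonate oxidation level, which methyl propiolate 9 supplies with one carbonyl masked as the alkyne.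

## Logic of the disconnections

**15 to 14.** The three O–CH2Ar bonds at O3, O7 and O3' are cut. The polyphenol is then released last and under neutral conditions, and until then only the chelated 5-hydroxyl is free. The gain is small in skeleton but removes all handling of the free polyphenol. The forward step must cleave two benzyl ethers and one 4-methoxybenzyl ether without reducing the C2=C3 bond.

**14 to 11 (key).** The C4a–C5 bond and the C7–O7 bond are cut, which opens ring A to a four-carbon ynoate chain on a monocyclic pyranone. C4a is the ring carbon of a lateral dienolate, C5 is at the ester oxidation level and becomes the 5-hydroxyl, and C7 is the electrophilic alkyne carbon that accepts the oxygen. In one sentence, the route is the folding of the 4-methoxybut-2-ynoate chain of 11 onto its own pyranone ring by alkoxide addition and Claisen closure. The gain is the loss of the whole tetrasubstituted ring A and of the 6-methoxy versus 8-methoxy question, since C8 and its oxygen are already in place. The forward step demands that pyranone C5 act as a carbon nucleophile and that the pyranone survive alkoxide.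

**11 to 10, then to 8 and 9.** The O–CH3 bond is cut first, then the C–C bond between the carbinol carbon (future C8) and the alkyne carbon (future C7). The aldehyde carbon of 8 keeps the oxygen that becomes the 8-methoxy group, and 9 delivers C5, C6 and C7 in one piece. The gain is a three-carbon shortening to a simple aldehyde. The forward steps need 1,2-addition to the aldehyde in the presence of the pyranone carbonyl, and methylation without base-induced isomerisation of the ynoate.

**8 to 7.** No skeletal bond is cut; the aldehyde is taken back to the primary alcohol. The alcohol is the form in which the carbon is bought and carried through the coupling. The forward step must oxidise the heteroallylic alcohol only as far as the aldehyde.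

**7 to 6 and 3.** The C2–C1' bond between ring C and ring B is cut. This is the one convergent cut, and the halogen on 6 sits at the only enol-activated position of the pyranone. The gain is two fragments of similar size, each two steps from a commercial compound. The forward coupling must tolerate a vinylogous acyl bromide and a free primary alcohol.

**6 to 5 to 4.** The O–benzyl bond and then the C–Br bond are cut. 4 is commercial and its only enol-activated C–H is the one that becomes C2 of 15. The forward steps need monobromination at that site and alkylation of the enolic oxygen in preference to the primary alcohol.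

**3 to 2 to 1.** The C–B bond and then the O–CH2Ar bond are cut. The C–H that becomes C1' is the only one of the ring not next to a substituent; electrophilic substitution of 1 would go ortho or para to oxygen instead. The forward borylation therefore needs a protecting group without unhindered C–H bonds of its own, hence 4-methoxybenzyl and not benzyl.

## Other disconnections considered

**Alternative 1:** the first plan to come to mind, cutting O1–C2 and the C3–O bond. Claisen–Schmidt condensation of acetophenone A1 with aldehyde A2 would give chalcone A3. Algar–Flynn–Oyamada oxidation (alkaline H2O2) would close ring C with the 3-hydroxyl in place to give A4, and hydrogenolysis would give 15. The chosen plan is preferred on structural grounds. Here the whole difficulty is moved into A1, whose free hydroxyl must be the one next to the methoxy group while the other ortho oxygen is blocked. Phloroglucinol-derived precursors offer both ortho oxygens, so A1 needs its own multi-step regiocontrolled synthesis, and the key step does nothing to help. Mechanistically, a 6'-alkoxy group twists the enone of A3 and is expected to favour attack at the alpha carbon (aurone formation) over six-membered closure. The step count is no lower.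

**Alternative 2:** cutting O1–C8a. Oxidation of hydroquinone diketone A5 would give acylquinone A6, and its enol oxygen would add to the quinone carbon next to the acyl group (oxa-Michael addition) to give 5,8-dihydroxy compound A7. Methylation of the 8-hydroxyl and hydrogenolysis would then give 15. The ring oxygen is forced onto the right carbon, which is attractive. However, A5 already has a free ortho hydroxyl that can close ring C in the ordinary sense (hemiketal formation and dehydration) to the 6-hydroxy isomer, and the oxidation must outrun this. The plan also needs a late selective methylation and a longer assembly of A5 (acylation, acyl migration), so it is longer and less secure than the chosen plan.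

**Alternative 3:** cutting ring A at C4a–C5 by a pericyclic route. A C6-metalated derivative of pyranone A9 would add to semisquarate A8, and O-methylation would give cyclobutenone A10. Thermolysis would open the four-membered ring (conrotatory, four electrons) to dienylketene A11, which would close by six-electron electrocyclisation and tautomerise to 14. The regiochemical logic is the same as in the chosen plan. The grounds against it are step economy and precedent: A8 needs several steps from squaric acid, and A9 must be metalated next to the ring oxygen, where 4-pyranones tend to suffer nucleophilic addition and ring opening. A tertiary cyclobutenol must also be methylated. The chosen plan reaches the same ring from 4 and 9 by polar steps.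

Key step: step 9

Remark: 15 is achiral; the stereocentre that appears in 10, 11 and 12 (and the one in 13) is carried as the racemate and disappears in step 9.

## Route

Step 1
Reactants: 1 2,3-dimethoxyphenol
Product: 2 1,2-dimethoxy-3-[(4-methoxybenzyl)oxy]benzene
Conditions: 4-methoxybenzyl chloride (1.1 equiv), K2CO3, DMF, 60 °C
Reagents that add atoms: 4-methoxybenzyl chloride, COc1ccc(CCl)cc1
Why: Williamson ether synthesis on the phenoxide. The 4-methoxybenzyl group is chosen because every C–H of its ring lies ortho to a substituent, which keeps it out of the borylation of step 2, and because it is removed by hydrogenolysis in step 10.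

Step 2
Reactants: 2 1,2-dimethoxy-3-[(4-methoxybenzyl)oxy]benzene
Product: 3 2-{3,4-dimethoxy-5-[(4-methoxybenzyl)oxy]phenyl}-4,4,5,5-tetramethyl-1,3,2-dioxaborolane
Conditions: B2pin2 (1.0 equiv), [Ir(OMe)(cod)]2 (1.5 mol %), 4,4'-di-tert-butyl-2,2'-bipyridine (3 mol %), THF, 80 °C
Reagents that add atoms: bis(pinacolato)diboron, CC1(C)OB(OC1(C)C)B1OC(C)(C)C(C)(C)O1
Why: Iridium-catalysed aromatic C–H borylation is under steric control and avoids C–H bonds ortho to substituents. C5–H of 2 (para to the central methoxy group) is the only C–H in the molecule flanked by two hydrogens, a site that electrophilic substitution cannot reach.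

Step 3
Reactants: 4 kojic acid (5-hydroxy-2-(hydroxymethyl)-4H-pyran-4-one)
Product: 5 2-bromo-3-hydroxy-6-(hydroxymethyl)-4H-pyran-4-one
Conditions: NBS (1.05 equiv), DMF, 0 °C to rt
Reagents that add atoms: N-bromosuccinimide, O=C1CCC(=O)N1Br
Why: Electrophilic bromination of the enol. C6 of kojic acid is the beta carbon of the C5 enol (the ortho position of a vinylogous phenol) and is the site at which kojic acid takes electrophiles; C3 has no such activation.

Step 4
Reactants: 5 2-bromo-3-hydroxy-6-(hydroxymethyl)-4H-pyran-4-one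
Product: 6 3-(benzyloxy)-2-bromo-6-(hydroxymethyl)-4H-pyran-4-one
Conditions: BnBr (1.1 equiv), K2CO3, DMF, rt
Reagents that add atoms: benzyl bromide, BrCc1ccccc1
Why: O-alkylation of the acidic enolic hydroxyl as its potassium salt. Carbonate does not deprotonate the primary alcohol, which stays free.

Step 5
Reactants: 6 3-(benzyloxy)-2-bromo-6-(hydroxymethyl)-4H-pyran-4-one; 3 2-{3,4-dimethoxy-5-[(4-methoxybenzyl)oxy]phenyl}-4,4,5,5-tetramethyl-1,3,2-dioxaborolane
Product: 7 3-(benzyloxy)-2-{3,4-dimethoxy-5-[(4-methoxybenzyl)oxy]phenyl}-6-(hydroxymethyl)-4H-pyran-4-one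
Conditions: Pd(dppf)Cl2 (5 mol %), K3PO4, 1,4-dioxane/H2O (10:1), 85 °C
Reagents that add atoms: none
Why: Suzuki–Miyaura coupling. The C–Br bond of 6 is a vinylogous acyl bromide and should add readily to zerovalent palladium, and the primary alcohol needs no protection.

Step 6
Reactants: 7 3-(benzyloxy)-2-{3,4-dimethoxy-5-[(4-methoxybenzyl)oxy]phenyl}-6-(hydroxymethyl)-4H-pyran-4-one
Product: 8 5-(benzyloxy)-6-{3,4-dimethoxy-5-[(4-methoxybenzyl)oxy]phenyl}-4-oxo-4H-pyran-2-carbaldehyde
Conditions: activated MnO2 (15 equiv), CH2Cl2, rt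
Reagents that add atoms: none
Why: MnO2 oxidation of an allylic-type (heteroaryl carbinol) alcohol, which should stop at the aldehyde and leave the benzylic ethers untouched.

Step 7
Reactants: 8 5-(benzyloxy)-6-{3,4-dimethoxy-5-[(4-methoxybenzyl)oxy]phenyl}-4-oxo-4H-pyran-2-carbaldehyde; 9 methyl propiolate
Product: 10 methyl 4-[5-(benzyloxy)-6-{3,4-dimethoxy-5-[(4-methoxybenzyl)oxy]phenyl}-4-oxo-4H-pyran-2-yl]-4-hydroxybut-2-ynoate (racemic)
Conditions: 9 (1.5 equiv), LiN(SiMe3)2 (1.4 equiv), THF, −78 °C; then 8, −78 °C; aq. NH4Cl at −78 °C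
Reagents that add atoms: none
Why: 1,2-addition of the lithium acetylide of 9 to the aldehyde, which is far more electrophilic than the vinylogous ester carbonyl of the pyranone. The new stereocentre forms as the racemate and needs no control, because it becomes the sp2 carbon C8 in step 9.

Step 8
Reactants: 10 methyl 4-[5-(benzyloxy)-6-{3,4-dimethoxy-5-[(4-methoxybenzyl)oxy]phenyl}-4-oxo-4H-pyran-2-yl]-4-hydroxybut-2-ynoate (racemic)
Product: 11 methyl 4-[5-(benzyloxy)-6-{3,4-dimethoxy-5-[(4-methoxybenzyl)oxy]phenyl}-4-oxo-4H-pyran-2-yl]-4-methoxybut-2-ynoate (racemic)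
Conditions: MeI (10 equiv), Ag2O (3 equiv), 4 Å molecular sieves, CH2Cl2, rt, dark
Reagents that add atoms: iodomethane, CI
Why: Purdie methylation. Ag2O activates MeI under nearly neutral conditions, so the acidic propargylic C–H should not be removed and prototropic isomerisation of the ynoate is avoided.

Step 9
Reactants: 11 methyl 4-[5-(benzyloxy)-6-{3,4-dimethoxy-5-[(4-methoxybenzyl)oxy]phenyl}-4-oxo-4H-pyran-2-yl]-4-methoxybut-2-ynoate (racemic)
Product: 14 3,7-bis(benzyloxy)-2-{3,4-dimethoxy-5-[(4-methoxybenzyl)oxy]phenyl}-5-hydroxy-8-methoxy-4H-chromen-4-one, via benzyloxy enoate 12 (not isolated), via dienone 13 (not isolated)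
Conditions: BnOH (4 equiv), NaH (2.2 equiv), THF, 0 °C; add 11, 0 to 40 °C; then 1 M HCl
Reagents that add atoms: benzyl alcohol, OCc1ccccc1
Why: Proposed new method: sodium benzyloxide adds to the alkyne carbon beta to the ester (oxa-Michael addition, direct or through the allenoate tautomer) to give enoate 12, and removal of the acidic C–H between the enoate and the pyranone gives a cross-conjugated dienolate that is nucleophilic at pyranone C5. This carbon attacks the ester carbonyl in a 6-(enolexo)-exo-trig Claisen (Dieckmann-type) closure of ring A, methoxide leaves to give dienone 13, and 13 enolises irreversibly to the aromatic phenoxide of 14. The closest known reaction types are the Dieckmann condensation, the base-induced Claisen folding of poly-beta-carbonyl chains to acylphloroglucinols (the biosynthetic mode of ring A formation) and the alkoxide addition to alkynoates; acylation of a 4-pyranone at its ring carbon through the lateral dienolate is the untested element. No stereocentre is set: the racemic centre of 11 and 12 becomes sp2 C8 and the C4a centre of 13 is lost on enolisation. The regiochemistry needs no selectivity because it is fixed by connectivity: C8 and its methoxy group are the former hydroxymethyl carbon of 4, O7 is the oxygen of benzyl alcohol and the C5 hydroxyl is the ester carbonyl, so a 6-methoxy isomer cannot form. The selectivity that is needed is carbon attack through C5 over intermolecular reactions of the chain; the tether allows only the six-membered closure, the (E) and (Z) isomers of 12 interconvert under the basic conditions so that the ester can reach C5, and the anionic pyranone is protected against ring-opening addition of alkoxide.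

Step 10
Reactants: 14 3,7-bis(benzyloxy)-2-{3,4-dimethoxy-5-[(4-methoxybenzyl)oxy]phenyl}-5-hydroxy-8-methoxy-4H-chromen-4-one
Product: 15 3,5,7-trihydroxy-2-(3-hydroxy-4,5-dimethoxyphenyl)-8-methoxy-4H-chromen-4-one
Conditions: H2 (1 atm), 10% Pd/C, THF/MeOH (1:1), rt
Reagents that add atoms: none
Why: Hydrogenolysis of the two benzyl ethers and the 4-methoxybenzyl ether under neutral conditions, which avoids acid and with it the Wessely–Moser rearrangement. The tetrasubstituted C2=C3 bond is part of a vinylogous ester and should not be reduced under these mild conditions.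

## Compound list

1 | 2,3-dimethoxyphenol | COc1cccc(O)c1OC | starting material
2 | 1,2-dimethoxy-3-[(4-methoxybenzyl)oxy]benzene | COc1ccc(COc2cccc(OC)c2OC)cc1 | intermediate
3 | 2-{3,4-dimethoxy-5-[(4-methoxybenzyl)oxy]phenyl}-4,4,5,5-tetramethyl-1,3,2-dioxaborolane | COc1ccc(COc2cc(B3OC(C)(C)C(C)(C)O3)cc(OC)c2OC)cc1 | intermediate
4 | kojic acid, 5-hydroxy-2-(hydroxymethyl)-4H-pyran-4-one | OCc1cc(=O)c(O)co1 | starting material
5 | 2-bromo-3-hydroxy-6-(hydroxymethyl)-4H-pyran-4-one | OCc1cc(=O)c(O)c(Br)o1 | intermediate
6 | 3-(benzyloxy)-2-bromo-6-(hydroxymethyl)-4H-pyran-4-one | OCc1cc(=O)c(OCc2ccccc2)c(Br)o1 | intermediate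
7 | 3-(benzyloxy)-2-{3,4-dimethoxy-5-[(4-methoxybenzyl)oxy]phenyl}-6-(hydroxymethyl)-4H-pyran-4-one | OCc1cc(=O)c(OCc2ccccc2)c(-c2cc(OC)c(OC)c(OCc3ccc(OC)cc3)c2)o1 | intermediate
8 | 5-(benzyloxy)-6-{3,4-dimethoxy-5-[(4-methoxybenzyl)oxy]phenyl}-4-oxo-4H-pyran-2-carbaldehyde | O=Cc1cc(=O)c(OCc2ccccc2)c(-c2cc(OC)c(OC)c(OCc3ccc(OC)cc3)c2)o1 | intermediate
9 | methyl propiolate | C#CC(=O)OC | starting material
10 | methyl 4-[5-(benzyloxy)-6-{3,4-dimethoxy-5-[(4-methoxybenzyl)oxy]phenyl}-4-oxo-4H-pyran-2-yl]-4-hydroxybut-2-ynoate (racemic) | COC(=O)C#CC(O)c1cc(=O)c(OCc2ccccc2)c(-c2cc(OC)c(OC)c(OCc3ccc(OC)cc3)c2)o1 | intermediate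
11 | methyl 4-[5-(benzyloxy)-6-{3,4-dimethoxy-5-[(4-methoxybenzyl)oxy]phenyl}-4-oxo-4H-pyran-2-yl]-4-methoxybut-2-ynoate (racemic) | COC(=O)C#CC(OC)c1cc(=O)c(OCc2ccccc2)c(-c2cc(OC)c(OC)c(OCc3ccc(OC)cc3)c2)o1 | intermediate
12 | methyl (E)-3-(benzyloxy)-4-[5-(benzyloxy)-6-{3,4-dimethoxy-5-[(4-methoxybenzyl)oxy]phenyl}-4-oxo-4H-pyran-2-yl]-4-methoxybut-2-enoate (racemic, formed in step 9 and not isolated) | COC(=O)/C=C(/OCc1ccccc1)C(OC)c1cc(=O)c(OCc2ccccc2)c(-c2cc(OC)c(OC)c(OCc3ccc(OC)cc3)c2)o1 | intermediate
13 | 3,7-bis(benzyloxy)-2-{3,4-dimethoxy-5-[(4-methoxybenzyl)oxy]phenyl}-8-methoxy-4aH-chromene-4,5-dione (racemic, formed in step 9 and not isolated) | O=C1C=C(OCc2ccccc2)C(OC)=C2OC(-c3cc(OC)c(OC)c(OCc4ccc(OC)cc4)c3)=C(OCc3ccccc3)C(=O)C12 | intermediate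
14 | 3,7-bis(benzyloxy)-2-{3,4-dimethoxy-5-[(4-methoxybenzyl)oxy]phenyl}-5-hydroxy-8-methoxy-4H-chromen-4-one | COc1c(OCc2ccccc2)cc(O)c2c(=O)c(OCc3ccccc3)c(-c3cc(OC)c(OC)c(OCc4ccc(OC)cc4)c3)oc12 | intermediate
15 | 3,5,7-trihydroxy-2-(3-hydroxy-4,5-dimethoxyphenyl)-8-methoxy-4H-chromen-4-one (CNP0225742.0) | COc1cc(-c2oc3c(OC)c(O)cc(O)c3c(=O)c2O)cc(O)c1OC | target

## Step count and risk

Total steps: 10. Longest linear sequence: 8 steps (steps 3 to 10 from 4; the branch from 1 through steps 1, 2 and 5 to 10 is equally long).

**Step 9 (key step, proposed new method).** What may go wrong: conjugate addition of benzyloxide to C2 or C6 of the pyranone with ring opening, oligomerisation of the allenoate formed by prototropy, or reprotonation of the dienolate faster than closure through the ring carbon.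

Fallback, known reactions only. The annulation of ring A onto the pyranone is given up and ring B is attached to a preformed chromone; the fallback sets out from 3 and returns to the route at 15. In the names below Ar stands for 3,4-dimethoxy-5-[(4-methoxybenzyl)oxy]phenyl.
- Commercial 5,7-dihydroxy-4H-chromen-4-one F1 is benzylated at the more acidic 7-hydroxyl (BnBr, K2CO3, acetone) to 7-(benzyloxy)-5-hydroxy-4H-chromen-4-one F2.
- Oxidative Heck coupling of F2 with 3 (Pd(O2CCF3)2, 1,10-phenanthroline, O2, DMSO/AcOH; divalent palladium transfers the aryl group to C2 and beta-hydride elimination restores the double bond) gives 7-(benzyloxy)-2-Ar-5-hydroxy-4H-chromen-4-one F3.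
- Elbs persulfate oxidation (K2S2O8, aqueous KOH/pyridine, then dilute acid) places oxygen para to the 5-hydroxyl, at C8, to give 7-(benzyloxy)-2-Ar-5,8-dihydroxy-4H-chromen-4-one F4.
- The non-chelated 8-hydroxyl is methylated (MeI, 1 equiv, K2CO3, acetone) to 7-(benzyloxy)-2-Ar-5-hydroxy-8-methoxy-4H-chromen-4-one F5.
- The 5-hydroxyl is benzylated (BnBr, K2CO3, DMF, 60 °C) to 5,7-bis(benzyloxy)-2-Ar-8-methoxy-4H-chromen-4-one F6.
- Epoxidation of C2=C3 with dimethyldioxirane and acid-induced opening gives 5,7-bis(benzyloxy)-2-Ar-3-hydroxy-8-methoxy-4H-chromen-4-one F7.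
- Hydrogenolysis under the conditions of step 10 gives 15.

This path is longer, and it relies on the para selectivity of the Elbs oxidation for the C8 oxygen.

**Step 5.** What may go wrong: hydrolytic addition–elimination at the bromine-bearing carbon under aqueous base, protodeboronation of the electron-rich boronate, and, one stage earlier, over-bromination or oxidation of 4 in step 3.

Fallback: the halogen is left out and the bond is made by C–H functionalisation; it sets out from 4 (with 3) and returns at 7. Benzylation of 4 (BnCl, NaOH, MeOH/H2O) gives 5-(benzyloxy)-2-(hydroxymethyl)-4H-pyran-4-one F8. Its C6–H, the only unsubstituted enone beta position, is arylated with 3 by oxidative Heck coupling (Pd(O2CCF3)2, 2,2'-bipyridine, O2, AcOH/DMSO) to give 7.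

**Step 8.** What may go wrong: prototropic isomerisation of the gamma-hydroxy ynoate to the allenoate or the gamma-oxo enoate before the slow O-methylation of a hindered, electron-poor alcohol.

Fallback: the methoxy group is put in before the C–C bond; it sets out from 8 and returns at 11, bypassing 10. Acetalisation (HC(OMe)3, cat. TsOH, MeOH) gives 3-(benzyloxy)-2-{3,4-dimethoxy-5-[(4-methoxybenzyl)oxy]phenyl}-6-(dimethoxymethyl)-4H-pyran-4-one F9. The oxocarbenium ion released from F9 by TMSOTf is trapped by the zinc acetylide made in the flask from 9 (ZnBr2, i-Pr2NEt, CH2Cl2) to give 11.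

**Step 10.** What may go wrong: over-reduction of the C2=C3 bond, or slow cleavage of the 4-methoxybenzyl ether that leaves partly protected material.

Fallback: a non-reductive, two-stage deprotection; it sets out from 14 and returns at 15. Acidolysis (TFA, anisole, CH2Cl2, 0 °C) removes the 4-methoxybenzyl group to give 3,7-bis(benzyloxy)-5-hydroxy-2-(3-hydroxy-4,5-dimethoxyphenyl)-8-methoxy-4H-chromen-4-one F10. BCl3 with pentamethylbenzene as cation scavenger (CH2Cl2, −78 °C) then cleaves both benzyl ethers to give 15.

## Further compounds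

F1 | step 9 | 5,7-dihydroxy-4H-chromen-4-one | O=c1ccoc2cc(O)cc(O)c12
F2 | step 9 | 7-(benzyloxy)-5-hydroxy-4H-chromen-4-one | O=c1ccoc2cc(OCc3ccccc3)cc(O)c12
F3 | step 9 | 7-(benzyloxy)-2-{3,4-dimethoxy-5-[(4-methoxybenzyl)oxy]phenyl}-5-hydroxy-4H-chromen-4-one | COc1ccc(COc2cc(-c3cc(=O)c4c(O)cc(OCc5ccccc5)cc4o3)cc(OC)c2OC)cc1
F4 | step 9 | 7-(benzyloxy)-2-{3,4-dimethoxy-5-[(4-methoxybenzyl)oxy]phenyl}-5,8-dihydroxy-4H-chromen-4-one | COc1ccc(COc2cc(-c3cc(=O)c4c(O)cc(OCc5ccccc5)c(O)c4o3)cc(OC)c2OC)cc1
F5 | step 9 | 7-(benzyloxy)-2-{3,4-dimethoxy-5-[(4-methoxybenzyl)oxy]phenyl}-5-hydroxy-8-methoxy-4H-chromen-4-one | COc1ccc(COc2cc(-c3cc(=O)c4c(O)cc(OCc5ccccc5)c(OC)c4o3)cc(OC)c2OC)cc1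
F6 | step 9 | 5,7-bis(benzyloxy)-2-{3,4-dimethoxy-5-[(4-methoxybenzyl)oxy]phenyl}-8-methoxy-4H-chromen-4-one | COc1ccc(COc2cc(-c3cc(=O)c4c(OCc5ccccc5)cc(OCc5ccccc5)c(OC)c4o3)cc(OC)c2OC)cc1
F7 | step 9 | 5,7-bis(benzyloxy)-2-{3,4-dimethoxy-5-[(4-methoxybenzyl)oxy]phenyl}-3-hydroxy-8-methoxy-4H-chromen-4-one | COc1ccc(COc2cc(-c3oc4c(OC)c(OCc5ccccc5)cc(OCc5ccccc5)c4c(=O)c3O)cc(OC)c2OC)cc1
F8 | step 5 | 5-(benzyloxy)-2-(hydroxymethyl)-4H-pyran-4-one | OCc1cc(=O)c(OCc2ccccc2)co1
F9 | step 8 | 3-(benzyloxy)-2-{3,4-dimethoxy-5-[(4-methoxybenzyl)oxy]phenyl}-6-(dimethoxymethyl)-4H-pyran-4-one | COC(OC)c1cc(=O)c(OCc2ccccc2)c(-c2cc(OC)c(OC)c(OCc3ccc(OC)cc3)c2)o1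
F10 | step 10 | 3,7-bis(benzyloxy)-5-hydroxy-2-(3-hydroxy-4,5-dimethoxyphenyl)-8-methoxy-4H-chromen-4-one | COc1cc(-c2oc3c(OC)c(OCc4ccccc4)cc(O)c3c(=O)c2OCc2ccccc2)cc(O)c1OC
A1 | alternative 1 | 1-[4,6-bis(benzyloxy)-2-hydroxy-3-methoxyphenyl]ethan-1-one | CC(=O)c1c(O)c(OC)c(OCc2ccccc2)cc1OCc1ccccc1
A2 | alternative 1 | 3-(benzyloxy)-4,5-dimethoxybenzaldehyde | COc1cc(C=O)cc(OCc2ccccc2)c1OC
A3 | alternative 1 | (E)-1-[4,6-bis(benzyloxy)-2-hydroxy-3-methoxyphenyl]-3-[3-(benzyloxy)-4,5-dimethoxyphenyl]prop-2-en-1-one | COc1cc(/C=C/C(=O)c2c(O)c(OC)c(OCc3ccccc3)cc2OCc2ccccc2)cc(OCc2ccccc2)c1OC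
A4 | alternative 1 | 5,7-bis(benzyloxy)-2-[3-(benzyloxy)-4,5-dimethoxyphenyl]-3-hydroxy-8-methoxy-4H-chromen-4-one | COc1cc(-c2oc3c(OC)c(OCc4ccccc4)cc(OCc4ccccc4)c3c(=O)c2O)cc(OCc2ccccc2)c1OC
A5 | alternative 2 | 2-(benzyloxy)-1-[4-(benzyloxy)-2,5-dihydroxyphenyl]-3-[3-(benzyloxy)-4,5-dimethoxyphenyl]propane-1,3-dione | COc1cc(C(=O)C(OCc2ccccc2)C(=O)c2cc(O)c(OCc3ccccc3)cc2O)cc(OCc2ccccc2)c1OC
A6 | alternative 2 | 2-(benzyloxy)-5-{2-(benzyloxy)-3-[3-(benzyloxy)-4,5-dimethoxyphenyl]-3-oxopropanoyl}cyclohexa-2,5-diene-1,4-dione | COc1cc(C(=O)C(OCc2ccccc2)C(=O)C2=CC(=O)C(OCc3ccccc3)=CC2=O)cc(OCc2ccccc2)c1OC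
A7 | alternative 2 | 3,7-bis(benzyloxy)-2-[3-(benzyloxy)-4,5-dimethoxyphenyl]-5,8-dihydroxy-4H-chromen-4-one | COc1cc(-c2oc3c(O)c(OCc4ccccc4)cc(O)c3c(=O)c2OCc2ccccc2)cc(OCc2ccccc2)c1OC
A8 | alternative 3 | 3-(benzyloxy)cyclobut-3-ene-1,2-dione | O=C1C=C(OCc2ccccc2)C1=O
A9 | alternative 3 | 3-(benzyloxy)-2-{3,4-dimethoxy-5-[(4-methoxybenzyl)oxy]phenyl}-4H-pyran-4-one | O=c1ccoc(-c2cc(OC)c(OC)c(OCc3ccc(OC)cc3)c2)c1OCc1ccccc1
A10 | alternative 3 | 3-(benzyloxy)-4-[5-(benzyloxy)-6-{3,4-dimethoxy-5-[(4-methoxybenzyl)oxy]phenyl}-4-oxo-4H-pyran-2-yl]-4-methoxycyclobut-2-en-1-one (racemic) | COC1(c2cc(=O)c(OCc3ccccc3)c(-c3cc(OC)c(OC)c(OCc4ccc(OC)cc4)c3)o2)C(=O)C=C1OCc1ccccc1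
A11 | alternative 3 | (Z)-3-(benzyloxy)-4-[5-(benzyloxy)-6-{3,4-dimethoxy-5-[(4-methoxybenzyl)oxy]phenyl}-4-oxo-4H-pyran-2-yl]-4-methoxybuta-1,3-dien-1-one | O=C=C/C(OCc1ccccc1)=C(/OC)c1cc(=O)c(OCc2ccccc2)c(-c2cc(OC)c(OC)c(OCc3ccc(OC)cc3)c2)o1
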